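C2, C3a, C7a and the other atom names follow 1-benzofuran numbering. Ring A is the carbocycle C3a–C4–C5–C6–C7–C7a and ring B is the tetrahydrofuran O1–C2–C3–C3a–C7a.
Enabling feature: rings A and B share the vinylogous ester O1–C7a=C7–C6=O. This puts C7a at the carboxyl level and, without the aryl group, C2 at the aldehyde level, so ring B is a disguised γ-alkoxy-γ-butyrolactone O1–C2(OR*)–C3–C3a–C7a(=O).
Key disconnections, all made in one flask: C7–C7a (Claisen closure of ring A, which opens the lactone and unmasks the C2 aldehyde), aryl–C2 (aryl Grignard, Felkin–Anh control), and O1–C7a (dehydrative re-closure of ring B).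
The lactone is the stereochemical template: menthyl acetal at C2 → C3 (anti conjugate methylation) → C3a (allylation, then Michael addition anti to the C3 methyl). C5 is set last by kinetic protonation.
Ring order: temporary lactone ring B → ring A → final ring B.

Key step: step 7

Remark: from the Michael addition up to the product of the key step, the methoxy-bearing carbon (future C5) is carried as a mixture of epimers, so the SMILES of these compounds leave it undefined.

Step 1
Reactants: 1 5-hydroxyfuran-2(5H)-one; 2 (+)-menthol
Product: 3 (5S)-5-{[(1S,2R,5S)-2-isopropyl-5-methylcyclohexyl]oxy}furan-2(5H)-one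
Conditions: neat, 100 °C, 20 h; crystallisation from petroleum ether; mother liquor re-equilibrated with cat. TsOH, CH2Cl2, rt, and recrystallised
Reagents that add atoms: none
Why: Thermal acetalisation of the cyclic pseudo-acid 1 with alcohol 2 gives both acetal epimers; the (5S) epimer, mirror image of the well-known crystalline (5R)-(−)-menthyl compound, should crystallise while the acid-labile acetal centre of the remainder is re-equilibrated, so the auxiliary fixes the first stereocentre.

Step 2
Reactants: 3 (5S)-5-(menthyloxy)furan-2(5H)-one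
Product: 4 (4S,5S)-4-methyl-5-{[(1S,2R,5S)-2-isopropyl-5-methylcyclohexyl]oxy}dihydrofuran-2(3H)-one
Conditions: MeMgBr (1.3 equiv), CuBr·SMe2 (10 mol %), THF/Me2S, −78 → −40 °C; sat. aq NH4Cl
Reagents that add atoms: methylmagnesium bromide, C[Mg]Br
Why: Copper-catalysed conjugate addition of a Grignard reagent to a γ-alkoxybutenolide should deliver the methyl group to the face anti to the bulky menthyloxy group, which sets the future C3 as S.

Step 3
Reactants: 4 (4S,5S)-4-methyl-5-(menthyloxy)dihydrofuran-2(3H)-one
Product: 5 (3S,4S,5S)-3-allyl-4-methyl-5-{[(1S,2R,5S)-2-isopropyl-5-methylcyclohexyl]oxy}dihydrofuran-2(3H)-one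
Conditions: LiN(iPr)2 (1.1 equiv), THF, −78 °C; allyl bromide (1.2 equiv), DMPU, −78 → −40 °C
Reagents that add atoms: allyl bromide, C=CCBr
Why: Lactone enolate alkylation with a reactive allylic halide should place allyl trans to the neighbouring methyl group, but this centre is planarised again in step 5, so its configuration is of no consequence.

Step 4
Reactants: 6 3,3-dimethoxybutan-2-one
Product: 7 3-methoxybut-3-en-2-one
Conditions: TsOH (1 mol %), hydroquinone (trace), neat, 140–150 °C, MeOH distilled off; then distillation of the product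
Reagents that add atoms: none
Why: Acid-catalysed elimination of methanol from an α-keto ketal (enol ether formation) is driven by removal of methanol and creates no stereocentre.

Step 5
Reactants: 5 (3S,4S,5S)-3-allyl-4-methyl-5-(menthyloxy)dihydrofuran-2(3H)-one; 7 3-methoxybut-3-en-2-one
Product: 8 (3S,4S,5S)-3-allyl-3-(2-methoxy-3-oxobutyl)-4-methyl-5-{[(1S,2R,5S)-2-isopropyl-5-methylcyclohexyl]oxy}dihydrofuran-2(3H)-one (both side-chain epimers)
Conditions: 5, LiN(iPr)2 (1.1 equiv), THF, −78 °C; 7 (1.5 equiv), −78 → −50 °C; AcOH, −78 °C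
Reagents that add atoms: none
Why: Aprotic Michael addition of the fully substituted lactone enolate to an α-substituted vinyl ketone (the α-substituent suppresses polymerisation as in α-silyl vinyl ketones) should take place on the enolate face anti to the adjacent methyl group (1,2-induction), which pushes allyl cis to methyl and sets the quaternary future C3a as S, while the methoxy carbon forms as a mixture that step 8 corrects.

Step 6
Reactants: 9 5-bromo-1,2,3-trimethoxybenzene
Product: 10 3,4,5-trimethoxyphenylmagnesium bromide (titrated THF solution)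
Conditions: Mg turnings, I2 (trace), THF, 40 °C
Reagents that add atoms: magnesium, [Mg]
Why: Direct magnesium insertion into an aryl bromide (Grignard formation) fixes the nucleophilic site at the ring carbon that electrophilic substitution of 1,2,3-trimethoxybenzene would not address; no stereocentre.

Step 7
Reactants: 8 (3S,4S,5S)-3-allyl-3-(2-methoxy-3-oxobutyl)-4-methyl-5-(menthyloxy)dihydrofuran-2(3H)-one; 10 3,4,5-trimethoxyphenylmagnesium bromide
Product: 13 (2R,3S,3aS)-3a-allyl-5-methoxy-3-methyl-2-(3,4,5-trimethoxyphenyl)-3,3a,4,5-tetrahydro-1-benzofuran-6(2H)-one (both C5 epimers), via formyl dione 11 (not isolated), via hydroxy dione 12 (not isolated)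
Conditions: 8, LiN(SiMe3)2 (2.1 equiv), THF, −78 → −30 °C; 10 (2.5 equiv), −78 → 0 °C; 1 M HCl, THF, 0 °C → rt
Reagents that add atoms: none
Why: Proposed new method: LiN(SiMe3)2 converts the methyl ketone of 8 into its enolate, C7 attacks the lactone carbonyl C7a (6-exo-trig Claisen/Dieckmann closure of ring A), and the adduct collapses by expelling O1 as a hemiacetal alkoxide that sheds lithium mentholate, so the template ring opens to aldehyde 11 with its 1,3-dione masked as an inert lithium diketonate. Grignard reagent 10 then adds to the only electrophile left, the C2 aldehyde, and acid closes ring B by 5-exo-trig attack of the new C2 hydroxyl of 12 on C7a followed by loss of water, a vinylogous esterification that leaves the C2–O bond untouched. The closest known reaction types are the addition of aryl Grignard reagents to ring-chain tautomeric pseudo-acids such as 2-formylbenzoic acid (3-arylphthalide synthesis), the one-pot reduction/Grignard sequence on esters that runs through metal hemiacetal alkoxides, and the base-induced cyclisation of δ-keto esters to cyclohexane-1,3-diones; new is their coupling through a γ-alkoxybutyrolactone. C2 is set by Felkin–Anh control, with the quaternary C3a as the large group anti to the incoming aryl and the C3 hydrogen next to its trajectory, which should give the syn (2R,3S) alcohol and hence the 2,3-cis tetrahydrofuran, while C3 and C3a are carried over from 8. The step needs chemoselectivity for the aldehyde over two ketones (secured by the diketonate), regioselective closure of ring B (secured by ring size, since only C7a can give a five-membered ring), and configurational integrity at C3 (secured by the low temperature, the hindered tertiary C3–H and partial storage of the aldehyde as its lithium hemiacetal).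

Step 8
Reactants: 13 (2R,3S,3aS)-3a-allyl-5-methoxy-3-methyl-2-(3,4,5-trimethoxyphenyl)-3,3a,4,5-tetrahydro-1-benzofuran-6(2H)-one (both C5 epimers)
Product: 15 target, via lithium dienolate 14 (not isolated)
Conditions: LiN(iPr)2 (1.2 equiv), THF, −78 °C; 2,6-di-tert-butyl-4-methylphenol (3 equiv), THF, −78 °C; H2O, cold neutral work-up
Reagents that add atoms: none
Why: Kinetic α′-deprotonation of the vinylogous ester planarises C5 of both epimers to the single dienolate 14 (stereoconvergent), and kinetic protonation by the bulky phenol should occur on the open face of ring A, anti to the C3a allyl group (held pseudo-axial because ring B keeps C3 pseudo-equatorial), which places methoxy cis to allyl (5R), the contra-thermodynamic epimer.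

Compound list
1 | 5-hydroxyfuran-2(5H)-one (racemic pseudo-acid) | O=C1C=CC(O)O1 | starting material
2 | (+)-menthol, (1S,2R,5S)-2-isopropyl-5-methylcyclohexan-1-ol | CC(C)[C@H]1CC[C@H](C)C[C@@H]1O | starting material
3 | (5S)-5-{[(1S,2R,5S)-2-isopropyl-5-methylcyclohexyl]oxy}furan-2(5H)-one | CC(C)[C@H]1CC[C@H](C)C[C@@H]1O[C@H]2OC(=O)C=C2 | intermediate
4 | (4S,5S)-4-methyl-5-{[(1S,2R,5S)-2-isopropyl-5-methylcyclohexyl]oxy}dihydrofuran-2(3H)-one (methyl trans to menthyloxy) | CC(C)[C@H]1CC[C@H](C)C[C@@H]1O[C@H]2OC(=O)C[C@@H]2C | intermediate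
5 | (3S,4S,5S)-3-allyl-4-methyl-5-{[(1S,2R,5S)-2-isopropyl-5-methylcyclohexyl]oxy}dihydrofuran-2(3H)-one (all-trans) | CC(C)[C@H]1CC[C@H](C)C[C@@H]1O[C@H]2OC(=O)[C@@H](CC=C)[C@@H]2C | intermediate
6 | 3,3-dimethoxybutan-2-one | CC(=O)C(C)(OC)OC | starting material
7 | 3-methoxybut-3-en-2-one | C=C(OC)C(C)=O | intermediate
8 | (3S,4S,5S)-3-allyl-3-(2-methoxy-3-oxobutyl)-4-methyl-5-{[(1S,2R,5S)-2-isopropyl-5-methylcyclohexyl]oxy}dihydrofuran-2(3H)-one (allyl cis to methyl; side-chain epimers) | CC(C)[C@H]1CC[C@H](C)C[C@@H]1O[C@H]2OC(=O)[C@@](CC=C)(CC(OC)C(C)=O)[C@@H]2C | intermediate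
9 | 5-bromo-1,2,3-trimethoxybenzene | COc1cc(Br)cc(OC)c1OC | starting material
10 | 3,4,5-trimethoxyphenylmagnesium bromide | COc1cc([Mg]Br)cc(OC)c1OC | intermediate
11 | (2S)-2-[(1S)-1-allyl-5-methoxy-2,4-dioxocyclohexyl]propanal, present in the flask as its lithium diketonate | O=C[C@@H](C)[C@]1(CC=C)CC(OC)C(=O)CC1=O | intermediate
12 | (4S)-4-allyl-4-[(1R,2S)-1-hydroxy-1-(3,4,5-trimethoxyphenyl)propan-2-yl]-6-methoxycyclohexane-1,3-dione | O[C@@H](c1cc(OC)c(OC)c(OC)c1)[C@@H](C)[C@]1(CC=C)CC(OC)C(=O)CC1=O | intermediate
13 | (2R,3S,3aS)-3a-allyl-5-methoxy-3-methyl-2-(3,4,5-trimethoxyphenyl)-3,3a,4,5-tetrahydro-1-benzofuran-6(2H)-one (aryl, methyl and allyl on one face; C5 epimers) | C=CC[C@@]12CC(OC)C(=O)C=C1O[C@@H](c1cc(OC)c(OC)c(OC)c1)[C@H]2C | intermediate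
14 | lithium (2R,3S,3aS)-3a-allyl-5-methoxy-3-methyl-2-(3,4,5-trimethoxyphenyl)-2,3,3a,4-tetrahydro-1-benzofuran-6-olate | C=CC[C@@]12CC(OC)=C([O-])C=C1O[C@@H](c1cc(OC)c(OC)c(OC)c1)[C@H]2C.[Li+] | intermediate
15 | (2R,3S,3aS,5R)-3a-allyl-5-methoxy-3-methyl-2-(3,4,5-trimethoxyphenyl)-3,3a,4,5-tetrahydro-1-benzofuran-6(2H)-one | C=CC[C@@]12C[C@@H](OC)C(=O)C=C1O[C@@H](c1cc(OC)c(OC)c(OC)c1)[C@H]2C | target

Total step count: 8
Longest linear sequence: 6 steps (1, 2, 3, 5, 7, 8)

Steps most likely to fail

1. Step 7.
- What may go wrong:
  - The liberated aldehyde may epimerise at C3 before the Grignard reagent arrives.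
  - The aldehyde may be captured by the diketonate carbon C7 in an intramolecular aldol reaction, giving a bridged bicyclo[3.2.1]octane.
  - The Claisen closure onto the hindered lactone carbonyl may stay incomplete at low temperature.
  - The acidic finish may ionise the benzylic C2–O bond and drift towards the 2,3-trans isomer.
- Fallback (known chemistry, sets out from 8, returns at 13): 8 is transacetalised with HC(OMe)3 and cat. camphorsulfonic acid in MeOH to the acyclic methyl ester dimethyl acetal F1. This is cyclised with KOtBu in THF (Dieckmann-type closure of a δ-keto ester) to the acetal-protected cyclohexane-1,3-dione F2. 1 M HCl in THF unmasks the aldehyde, which closes to the bicyclic lactol F3 (anomers). F3 is treated with three equivalents of 10 in THF at −78 → 0 °C; the first equivalent deprotonates and opens the lactol to the magnesium diketonate of 11. Mild acidic work-up takes 12 on to 13.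

2. Step 8.
- What may go wrong:
  - Protonation may follow the torsionally preferred axial trajectory on the allyl face.
  - The coordinated amine may return its proton unselectively.
  - The product may equilibrate to the equatorial methoxy epimer during quench or chromatography.
- Fallback (sets out from 13, returns at 15): dienolate 14 is trapped with Me3SiCl as the trimethylsilyl dienol ether F4. F4 is isolated free of amine and protonated under reagent control with catalytic 3,3'-bis(2,4,6-triisopropylphenyl)-1,1'-binaphthyl-2,2'-diyl N-triflyl thiophosphoramide and phenol as the stoichiometric proton source in toluene at low temperature. The catalyst enantiomer that reinforces the substrate bias is chosen by experiment.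

3. Step 5.
- What may go wrong:
  - The hindered enolate may add 1,2 to the ketone.
  - The acceptor may oligomerise.
  - Proton transfer from the acidic adduct may quench the enolate.
  - The distant menthyloxy group may erode the facial selectivity.
- Fallback (sets out from 5, returns at 8): 5 is converted with LiN(iPr)2 and tBuMe2SiCl in THF/DMPU into the tert-butyldimethylsilyl ketene acetal F5. F5 undergoes a fluoride-catalysed Mukaiyama–Michael (group-transfer) addition to 7 with [(Me2N)3S][Me3SiF2] in THF, giving the silyl enol ether adduct F6. Dilute aqueous citric acid hydrolyses F6 to 8.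

Further compounds
F1 | step 7 | methyl (2S)-2-allyl-2-[(2S)-1,1-dimethoxypropan-2-yl]-4-methoxy-5-oxohexanoate (C4 epimers) | COC(OC)[C@@H](C)[C@](CC=C)(CC(OC)C(C)=O)C(=O)OC
F2 | step 7 | (4S)-4-allyl-4-[(2S)-1,1-dimethoxypropan-2-yl]-6-methoxycyclohexane-1,3-dione (C6 epimers) | COC(OC)[C@@H](C)[C@]1(CC=C)CC(OC)C(=O)CC1=O
F3 | step 7 | (3S,3aS)-3a-allyl-2-hydroxy-5-methoxy-3-methyl-3,3a,4,5-tetrahydro-1-benzofuran-6(2H)-one (anomers, C5 epimers) | C=CC[C@@]12CC(OC)C(=O)C=C1OC(O)[C@H]2C
F4 | step 8 | (2R,3S,3aS)-3a-allyl-5-methoxy-3-methyl-2-(3,4,5-trimethoxyphenyl)-6-(trimethylsilyloxy)-2,3,3a,4-tetrahydro-1-benzofuran | C=CC[C@@]12CC(OC)=C(O[Si](C)(C)C)C=C1O[C@@H](c1cc(OC)c(OC)c(OC)c1)[C@H]2C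
F5 | step 5 | (2S,3S)-4-allyl-5-(tert-butyldimethylsilyloxy)-3-methyl-2-{[(1S,2R,5S)-2-isopropyl-5-methylcyclohexyl]oxy}-2,3-dihydrofuran | CC(C)[C@H]1CC[C@H](C)C[C@@H]1O[C@H]2OC(O[Si](C)(C)C(C)(C)C)=C(CC=C)[C@@H]2C
F6 | step 5 | (3S,4S,5S)-3-allyl-3-[3-(tert-butyldimethylsilyloxy)-2-methoxybut-2-en-1-yl]-4-methyl-5-{[(1S,2R,5S)-2-isopropyl-5-methylcyclohexyl]oxy}dihydrofuran-2(3H)-one | CC(C)[C@H]1CC[C@H](C)C[C@@H]1O[C@H]2OC(=O)[C@@](CC=C)(CC(OC)=C(C)O[Si](C)(C)C(C)(C)C)[C@@H]2C
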